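| flask | starting material | coupling partner | second substrate | remark | time |
|---|---|---|---|---|---|
| larch | 0.020 M (in portions, 3) | 0.026 M | 2 mM | run made earlier; portions every 6.0 h |  |
| oak | 0.020 M (in portions, 3) | 0.026 M | 3 mM | run made earlier; portions every 6.0 h |  |
| maple | 0.010 M (in portions, 3) | 0.026 M | 4 mM | run made earlier; portions every 6.0 h |  |
| flask | 0.020 M (in portions, 3) | 0.0260 M | 4.00 mM | the portions of starting material follow each other after 6.0 h, the first at the start | 15 d |

| run | time / d | starting material / % | target / % | isomer of the product / % |
|---|---|---|---|---|
| larch | 1.25 | 55 | 27 | 17 |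
| larch | 2.00 | 43 | 26 | 25 |
| larch | 3.00 | 40 | 21 | 37 |
| larch | 5.00 | 36 | 19 | 41 |
| larch | 8.00 | 37 | 18 | 47 |
| larch | 12.0 | 38 | 21 | 43 |
| larch | 20.0 | 40 | 17 | 45 |
| oak | 2.50 | 44 | 24 | 34 |
| oak | 5.00 | 40 | 22 | 42 |
| oak | 8.00 | 39 | 18 | 39 |
| oak | 10.0 | 38 | 15 | 43 |
| oak | 12.0 | 37 | 20 | 42 |
| oak | 15.0 | 37 | 19 | 43 |
| oak | 20.0 | 39 | 16 | 44 |
| maple | 1.25 | 42 | 34 | 22 |
| maple | 2.50 | 39 | 26 | 36 |
| maple | 5.00 | 33 | 25 | 43 |
| maple | 10.0 | 29 | 21 | 48 |
| maple | 20.0 | 32 | 19 | 48 |

(standard deviation of a reading: 2 percentage points)

- the numbers in the tables scatter with a standard deviation of 2 percentage points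
- the reaction counts as stopped when no species that holds the starting material changes by six tenths of a point or more over the second half of the time

- the state of affairs at 15 d: stopped, and by what, or still going (forward and back rates have come level / it is still moving / the coupling partner has run out first / all of the starting material has reacted)
- conversion of starting material at 15 d
- amount of target at 15 d, in percent of the starting material charged
- amount of isomer of the product at 15 d, in percent of the starting material charged

Waiting does not take the starting material to zero: the maple run holds 29% at 10.0 d and 32% at 20.0 d, a step inside the scatter, although its coupling partner (0.026 M) exceeds its starting material (0.010 M). The earlier runs climb a ladder in time, which I count in powers of ten short of the asked time: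

| Rung | Time | Powers of ten short |
|---|---|---|
| last portion in | 0.500 d | 1.48 |
| oak: starting material near its level, 44% | 2.50 d | 0.778 |
| larch: isomer near its level, 41% | 5.00 d | 0.477 |
| oak: changes within scatter | 10.0 d | 0.176 |

The top rung lies below 15 d, so I expect the flask to end level, under thermodynamic control.

An end quotient should then serve. I assume that by the plateau each second substrate has taken one coupling partner and that the second substrate is used up. From larch I get 0.134 mM⁻¹ and from maple 0.137 mM⁻¹. Their mean is 0.135 mM⁻¹, the plateau quotient: ([target] + [isomer]) / ([starting material][coupling partner]). In logarithms, the logarithm of reacted over free starting material equals that of the quotient times [coupling partner]. For the flask I reckon 11.7 mM reacted, a conversion of 58.3%.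

The forecast says: forward and back rates have come level, conversion 62%, target 18%, isomer 44%. It holds that the second substrate “doesn't shift the end point and is at most kinetic”, and it uses 0.12 per mM. Its conversion stands above mine by 3.7 percentage points.

    starting material + coupling partner ⇌ target (K = 43.0 L mol⁻¹, k = 0.00165 L mol⁻¹ s⁻¹)
    second substrate + coupling partner → second product (k = 2.40 × 10⁻⁴ L mol⁻¹ s⁻¹)
    target ⇌ isomer of the product (K = 2.30, k = 8.91 × 10⁻⁶ s⁻¹)

The flask gives: forward and back rates have come level, with conversion 59.3%, target 17.9%, isomer 41.4%, and second product 0.00389 M. In the flask the half-life of the slowest mode, 3.24 d, is shorter than the 15 d allowed, and conversion at 150 d is still 59.1%. With coupling partner at 39% of its charge, the quotient gives a logarithm of 0.142, and the flask's reacted over free gives 0.164. A neighbouring flask, with 0.10 M of coupling partner and 78% of it left, gives 1.02 against 1.04, at a conversion of 91.7%.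

The readings come from a simulation from invented constants, and the scatter is random.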